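The plan cuts the C1''–C2'' bond of the lavandulyl chain. C1'' is a benzylic methylene on C8 of ring A, flanked by the oxygens on C7 and C8a, and its neighbour C2'' is stereogenic. C8=C1'' is therefore read as an o-quinone methide and C2'' as the alpha-carbon of a chiral carbene-bound enolate. One catalytic operation forms C1''–C2'', sets (R)-C2'' and ties the future isopropenyl carbon C3'' to a ring A oxygen as a temporary dihydrocoumarin lactone. The precursor is a 2-silyloxy-6-(methoxymethoxy)benzyl bromide, paired with 5-methylhex-4-enoyl imidazole. Afterwards the MOM group directs ring lithiation, and C2 is set by rhodium-catalysed aryl addition to a chromone.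

Key step: step 8

Assumption: the absolute sense of induction of the chiral triazolium salt (step 8) and of the chiral diene ligand (step 18) is assigned by analogy with simpler substrates; if a first run shows the opposite sense, the equally available mirror-image catalyst is used.
Notation: (2R)-lavandulyl = (2R)-5-methyl-2-(prop-1-en-2-yl)hex-4-en-1-yl.

Step 1
Reactants: 1 2,6-dihydroxybenzaldehyde
Product: 2 2-hydroxy-6-(methoxymethoxy)benzaldehyde
Conditions: MOMCl (1.0 equiv), i-Pr2NEt, CH2Cl2, 0 °C
Reagents that add atoms: chloromethyl methyl ether, COCCl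
Why: Phenol O-alkylation with one equivalent of chloride; once the first phenol is capped, the remaining OH is locked in a strong hydrogen bond to the aldehyde and is far less nucleophilic, so mono-protection should prevail.

Step 2
Reactants: 2 2-hydroxy-6-(methoxymethoxy)benzaldehyde
Product: 3 2-(tert-butyldimethylsilyloxy)-6-(methoxymethoxy)benzaldehyde
Conditions: TBSCl, imidazole, DMF, rt
Reagents that add atoms: tert-butyldimethylsilyl chloride, CC(C)(C)[Si](C)(C)Cl
Why: Imidazole-promoted silylation of a phenol installs the fluoride-labile trigger next to a MOM ether that fluoride does not touch.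

Step 3
Reactants: 3 2-(tert-butyldimethylsilyloxy)-6-(methoxymethoxy)benzaldehyde
Product: 4 [2-(tert-butyldimethylsilyloxy)-6-(methoxymethoxy)phenyl]methanol
Conditions: NaBH4, MeOH/THF, -10 to 0 °C, short contact; pH 7 buffer
Reagents that add atoms: none
Why: Borohydride reduction of the aldehyde; low temperature and a buffered quench suppress aryl-to-benzyl oxygen-to-oxygen silyl migration in the alkoxide.

Step 4
Reactants: 4 [2-(tert-butyldimethylsilyloxy)-6-(methoxymethoxy)phenyl]methanol
Product: 5 tert-butyl[2-(bromomethyl)-3-(methoxymethoxy)phenoxy]dimethylsilane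
Conditions: CBr4, PPh3 (added last, in portions), CH2Cl2, -20 to 0 °C; fast filtration through Et3N-deactivated silica, used the same day
Reagents that add atoms: carbon tetrabromide, BrC(Br)(Br)Br
Why: The Appel reaction converts the electron-rich benzylic alcohol into the bromide under neutral conditions, so neither acetal nor silyl ether meets acid.

Step 5
Reactants: 6 2-methylbut-3-en-2-ol; 7 triethyl orthoacetate
Product: 8 ethyl 5-methylhex-4-enoate
Conditions: EtCO2H (cat.), 140 °C, EtOH distilled off
Reagents that add atoms: none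
Why: Johnson–Claisen rearrangement; acid-catalysed exchange at the orthoester and a [3,3]-sigmatropic shift transpose the tertiary allylic alcohol into the trisubstituted prenyl-type alkene.

Step 6
Reactants: 8 ethyl 5-methylhex-4-enoate
Product: 9 5-methylhex-4-enoic acid
Conditions: LiOH, THF/MeOH/H2O, rt; then 1 M HCl
Reagents that add atoms: lithium hydroxide, [Li+].[OH-]
Why: Plain ester saponification on a substrate with no other reactive group.

Step 7
Reactants: 9 5-methylhex-4-enoic acid
Product: 10 1-(imidazol-1-yl)-5-methylhex-4-en-1-one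
Conditions: CDI, CH2Cl2, rt
Reagents that add atoms: 1,1'-carbonyldiimidazole, O=C(n1ccnc1)n1ccnc1
Why: CDI activation gives an isolable acyl imidazole, an acyl donor reactive enough to be intercepted by a carbene yet stable to fluoride at low temperature.

Step 8
Reactants: 5 tert-butyl[2-(bromomethyl)-3-(methoxymethoxy)phenoxy]dimethylsilane; 10 1-(imidazol-1-yl)-5-methylhex-4-en-1-one (1.5 equiv)
Product: 13 (3R)-5-(methoxymethoxy)-3-(3-methylbut-2-en-1-yl)chroman-2-one, via o-quinone methide 11 (not isolated), via azolium enolate 12 (not isolated)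
Conditions: (5aS,10bR)-2-mesityl-5a,10b-dihydro-4H,6H-indeno[2,1-b][1,2,4]triazolo[4,3-d][1,4]oxazin-2-ium tetrafluoroborate (15 mol %), CsF, 18-crown-6, 4 Å MS, THF, -20 °C; neutral work-up
Reagents that add atoms: none
Why: Sparingly soluble CsF strips only the TBS group of 5 and the phenoxide expels bromide by 1,4-elimination to give o-quinone methide 11, while the carbene adds to 10, releases imidazole and, after loss of the acidified alpha-proton, becomes the Z-azolium enolate 12. The enolate alpha-carbon adds in Michael fashion to the exocyclic methylene of 11 (C1''–C2'' bond, driven by rearomatisation), and the liberated phenoxide then attacks the acyl azolium in a 6-exo-trig acyl transfer that closes the lactone and frees the carbene. This is the known carbene-catalysed enantioselective formal [4+2] annulation of fluoride-generated o-quinone methides with acyl-imidazole-derived enolates to 3-substituted dihydrocoumarins. The only new stereocentre, C3 of 13 (C2'' of the target), is fixed by the catalyst, whose indane wall blocks one enolate face so that the methylene carbon should bond to the Si face of the alpha-carbon and give R. The step needs chemoselective desilylation (the MOM ether is inert to fluoride), trapping of 11 faster than its oligomerisation or capture by imidazole (slow release keeps 11 dilute and its alkoxy donor tempers it), and survival of the epimerisable alpha-centre (low temperature, weakly basic medium). Regiochemistry is not at stake, since 11 offers a single unsubstituted electrophilic terminus and a single phenoxide oxygen.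

Step 9
Reactants: 13 (3R)-5-(methoxymethoxy)-3-(3-methylbut-2-en-1-yl)chroman-2-one
Product: 14 (2R)-2-[2-hydroxy-6-(methoxymethoxy)benzyl]-N-methoxy-N,5-dimethylhex-4-enamide
Conditions: Me(MeO)NH·HCl, AlMe3, CH2Cl2, 0 °C; aq. potassium sodium tartrate
Reagents that add atoms: N,O-dimethylhydroxylamine hydrochloride, CNOC.Cl
Why: Weinreb aminolysis; the weakly basic aluminium amide opens the activated aryl ester at 0 °C without enolising C2''.

Step 10
Reactants: 14 (2R)-2-[2-hydroxy-6-(methoxymethoxy)benzyl]-N-methoxy-N,5-dimethylhex-4-enamide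
Product: 15 (2R)-N-methoxy-2-[2-(methoxymethoxy)-6-(triisopropylsilyloxy)benzyl]-N,5-dimethylhex-4-enamide
Conditions: TIPSCl, imidazole, DMF, rt
Reagents that add atoms: triisopropylsilyl chloride, CC(C)[Si](Cl)(C(C)C)C(C)C
Why: Phenol silylation stops relactonisation and later hemiketal formation, and the base-robust TIPS ether then serves as the O7 protecting group up to the last step.

Step 11
Reactants: 15 (2R)-N-methoxy-2-[2-(methoxymethoxy)-6-(triisopropylsilyloxy)benzyl]-N,5-dimethylhex-4-enamide
Product: 16 (3R)-3-[2-(methoxymethoxy)-6-(triisopropylsilyloxy)benzyl]-6-methylhept-5-en-2-one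
Conditions: MeMgBr, THF, -20 to 0 °C; cold aq. NH4Cl
Reagents that add atoms: methylmagnesium bromide, C[Mg]Br
Why: Weinreb ketone synthesis; the chelated adduct prevents over-addition and masks the carbonyl until the cold quench, so the alpha-centre is not enolised.

Step 12
Reactants: 16 (3R)-3-[2-(methoxymethoxy)-6-(triisopropylsilyloxy)benzyl]-6-methylhept-5-en-2-one
Product: 17 {3-(methoxymethoxy)-2-[(2R)-5-methyl-2-(prop-1-en-2-yl)hex-4-en-1-yl]phenoxy}triisopropylsilane
Conditions: Cp2TiMe2, toluene, 70 °C, dark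
Reagents that add atoms: dimethyltitanocene Cp2TiMe2, C[Ti](C)(C1C=CC=C1)C1C=CC=C1
Why: Petasis methylenation; thermally formed Cp2Ti=CH2 is non-basic and olefinates the enolisable ketone through an oxatitanacyclobutane, so C2'' is retained and is no longer epimerisable from here on.

Step 13
Reactants: 17 {3-(methoxymethoxy)-2-[(2R)-5-methyl-2-(prop-1-en-2-yl)hex-4-en-1-yl]phenoxy}triisopropylsilane
Product: 19 1-{2-(methoxymethoxy)-3-[(2R)-lavandulyl]-4-(triisopropylsilyloxy)phenyl}ethan-1-one, via aryllithium 18 (not isolated)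
Conditions: n-BuLi, TMEDA, Et2O, 0 °C; then MeC(O)N(OMe)Me, -78 °C to rt; aq. NH4Cl
Reagents that add atoms: N-methoxy-N-methylacetamide, CC(=O)N(C)OC
Why: Directed ortho-metalation; the MOM oxygens bind lithium and the only ring hydrogen ortho to OMOM (the future C4a) is removed, the bulky OTIPS being a poor director, and the Weinreb amide acylates the aryllithium without over-addition.

Step 14
Reactants: 19 1-{2-(methoxymethoxy)-3-[(2R)-lavandulyl]-4-(triisopropylsilyloxy)phenyl}ethan-1-one
Product: 21 1-{2-hydroxy-3-[(2R)-lavandulyl]-4-(triisopropylsilyloxy)phenyl}ethan-1-one, via aryl TMS ether 20 (not isolated)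
Conditions: TMSOTf, 2,2'-bipyridyl, MeCN, 0 °C to rt; then H2O, rt
Reagents that add atoms: none
Why: Silyl triflate/bipyridyl cleavage of an aromatic MOM ether runs through the TMS ether in a buffered, proton-free medium, so the lavandulyl alkenes and the TIPS ether are spared and any silyl enol ether reverts to the ketone in the aqueous stage.

Step 15
Reactants: 21 1-{2-hydroxy-3-[(2R)-lavandulyl]-4-(triisopropylsilyloxy)phenyl}ethan-1-one
Product: 23 8-[(2R)-lavandulyl]-7-(triisopropylsilyloxy)-4H-chromen-4-one, via enaminone 22 (not isolated)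
Conditions: Me2NCH(OMe)2, toluene, 80 °C; evaporate; then AcOH, 60 °C
Reagents that add atoms: N,N-dimethylformamide dimethyl acetal, COC(OC)N(C)C
Why: This is the standard enaminone route to 2,3-unsubstituted chromones (condensation of the methyl ketone with the amide acetal, then phenol addition to the beta-carbon and loss of dimethylamine), and the weak acid is too mild to protonate the alkenes or cleave the silyl ether.

Step 16
Reactants: 24 4-bromo-3-methoxyphenol
Product: 25 (4-bromo-3-methoxyphenoxy)triisopropylsilane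
Conditions: TIPSCl, imidazole, DMF, rt
Reagents that add atoms: triisopropylsilyl chloride, CC(C)[Si](Cl)(C(C)C)C(C)C
Why: Routine phenol silylation gives ring B the same fluoride-labile group as ring A, so that one final operation unmasks both phenols.

Step 17
Reactants: 25 (4-bromo-3-methoxyphenoxy)triisopropylsilane
Product: 27 [2-methoxy-4-(triisopropylsilyloxy)phenyl]boronic acid, via aryllithium 26 (not isolated)
Conditions: n-BuLi, THF, -78 °C; B(Oi-Pr)3, -78 °C to rt; 1 M HCl, 0 °C, brief
Reagents that add atoms: triisopropyl borate, CC(C)OB(OC(C)C)OC(C)C; water, O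
Why: Bromine–lithium exchange followed by borylation and hydrolysis; lithium sits para to the silyloxy group, so no silyl migration to carbon can occur.

Step 18
Reactants: 23 8-[(2R)-lavandulyl]-7-(triisopropylsilyloxy)-4H-chromen-4-one; 27 [2-methoxy-4-(triisopropylsilyloxy)phenyl]boronic acid (3 equiv, in portions)
Product: 28 (2S)-8-[(2R)-lavandulyl]-2-[2-methoxy-4-(triisopropylsilyloxy)phenyl]-7-(triisopropylsilyloxy)chroman-4-one
Conditions: [RhCl(C2H4)2]2 (2.5 mol %), (1S,4S)-2,5-diphenylbicyclo[2.2.2]octa-2,5-diene (5.5 mol %), K3PO4 (0.3 equiv), toluene/H2O 10:1, 40 °C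
Reagents that add atoms: none
Why: Hayashi–Miyaura asymmetric 1,4-addition, known for chromones; the aryl-rhodium species inserts into C2=C3 on the face left open by the C2-symmetric diene (Re face at C2), which sets 2S under catalyst control independently of the remote C2'', and hydrolysis of the rhodium enolate releases the flavanone.

Step 19
Reactants: 28 (2S)-8-[(2R)-lavandulyl]-2-[2-methoxy-4-(triisopropylsilyloxy)phenyl]-7-(triisopropylsilyloxy)chroman-4-one
Product: 29 alopecurone G
Conditions: TBAF/AcOH (1:1), THF, 0 °C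
Reagents that add atoms: none
Why: Fluoride desilylation of both aryl TIPS ethers; the acetic acid buffer keeps the phenoxides protonated, which prevents retro-oxa-Michael opening and hence epimerisation at C2, and no acid strong enough to cyclise the 7-OH onto the lavandulyl alkenes is present.

Compound list
1 | 2,6-dihydroxybenzaldehyde | O=Cc1c(O)cccc1O | starting material
2 | 2-hydroxy-6-(methoxymethoxy)benzaldehyde | COCOc1cccc(O)c1C=O | intermediate
3 | 2-(tert-butyldimethylsilyloxy)-6-(methoxymethoxy)benzaldehyde | COCOc1cccc(O[Si](C)(C)C(C)(C)C)c1C=O | intermediate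
4 | [2-(tert-butyldimethylsilyloxy)-6-(methoxymethoxy)phenyl]methanol | COCOc1cccc(O[Si](C)(C)C(C)(C)C)c1CO | intermediate
5 | tert-butyl[2-(bromomethyl)-3-(methoxymethoxy)phenoxy]dimethylsilane | COCOc1cccc(O[Si](C)(C)C(C)(C)C)c1CBr | intermediate
6 | 2-methylbut-3-en-2-ol | C=CC(C)(C)O | starting material
7 | triethyl orthoacetate | CCOC(C)(OCC)OCC | starting material
8 | ethyl 5-methylhex-4-enoate | CCOC(=O)CCC=C(C)C | intermediate
9 | 5-methylhex-4-enoic acid | CC(C)=CCCC(=O)O | intermediate
10 | 1-(imidazol-1-yl)-5-methylhex-4-en-1-one | CC(C)=CCCC(=O)n1ccnc1 | intermediate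
11 | 5-(methoxymethoxy)-6-methylidenecyclohexa-2,4-dien-1-one (o-quinone methide, not isolated) | C=C1C(=O)C=CC=C1OCOC | intermediate
12 | (Z)-1-[(5aS,10bR)-2-mesityl-5a,10b-dihydro-4H,6H-indeno[2,1-b][1,2,4]triazolo[4,3-d][1,4]oxazin-2-ium-1-yl]-5-methylhexa-1,4-dien-1-olate (azolium enolate, not isolated) | CC(C)=CC/C=C(\[O-])c1n2c(n[n+]1-c1c(C)cc(C)cc1C)CO[C@H]1Cc3ccccc3[C@@H]21 | intermediate
13 | (3R)-5-(methoxymethoxy)-3-(3-methylbut-2-en-1-yl)chroman-2-one | O=C1Oc2cccc(OCOC)c2C[C@H]1CC=C(C)C | intermediate
14 | (2R)-2-[2-hydroxy-6-(methoxymethoxy)benzyl]-N-methoxy-N,5-dimethylhex-4-enamide | CON(C)C(=O)[C@H](CC=C(C)C)Cc1c(O)cccc1OCOC | intermediate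
15 | (2R)-N-methoxy-2-[2-(methoxymethoxy)-6-(triisopropylsilyloxy)benzyl]-N,5-dimethylhex-4-enamide | CON(C)C(=O)[C@H](CC=C(C)C)Cc1c(O[Si](C(C)C)(C(C)C)C(C)C)cccc1OCOC | intermediate
16 | (3R)-3-[2-(methoxymethoxy)-6-(triisopropylsilyloxy)benzyl]-6-methylhept-5-en-2-one | CC(=O)[C@H](CC=C(C)C)Cc1c(O[Si](C(C)C)(C(C)C)C(C)C)cccc1OCOC | intermediate
17 | {3-(methoxymethoxy)-2-[(2R)-5-methyl-2-(prop-1-en-2-yl)hex-4-en-1-yl]phenoxy}triisopropylsilane | C=C(C)[C@H](CC=C(C)C)Cc1c(O[Si](C(C)C)(C(C)C)C(C)C)cccc1OCOC | intermediate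
18 | {2-(methoxymethoxy)-3-[(2R)-lavandulyl]-4-(triisopropylsilyloxy)phenyl}lithium (not isolated) | C=C(C)[C@H](CC=C(C)C)Cc1c(O[Si](C(C)C)(C(C)C)C(C)C)ccc([Li])c1OCOC | intermediate
19 | 1-{2-(methoxymethoxy)-3-[(2R)-lavandulyl]-4-(triisopropylsilyloxy)phenyl}ethan-1-one | C=C(C)[C@H](CC=C(C)C)Cc1c(O[Si](C(C)C)(C(C)C)C(C)C)ccc(C(C)=O)c1OCOC | intermediate
20 | 1-{3-[(2R)-lavandulyl]-4-(triisopropylsilyloxy)-2-(trimethylsilyloxy)phenyl}ethan-1-one (not isolated) | C=C(C)[C@H](CC=C(C)C)Cc1c(O[Si](C(C)C)(C(C)C)C(C)C)ccc(C(C)=O)c1O[Si](C)(C)C | intermediate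
21 | 1-{2-hydroxy-3-[(2R)-lavandulyl]-4-(triisopropylsilyloxy)phenyl}ethan-1-one | C=C(C)[C@H](CC=C(C)C)Cc1c(O[Si](C(C)C)(C(C)C)C(C)C)ccc(C(C)=O)c1O | intermediate
22 | (E)-3-(dimethylamino)-1-{2-hydroxy-3-[(2R)-lavandulyl]-4-(triisopropylsilyloxy)phenyl}prop-2-en-1-one (not isolated) | C=C(C)[C@H](CC=C(C)C)Cc1c(O[Si](C(C)C)(C(C)C)C(C)C)ccc(C(=O)/C=C/N(C)C)c1O | intermediate
23 | 8-[(2R)-lavandulyl]-7-(triisopropylsilyloxy)-4H-chromen-4-one | C=C(C)[C@H](CC=C(C)C)Cc1c(O[Si](C(C)C)(C(C)C)C(C)C)ccc2c1OC=CC2=O | intermediate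
24 | 4-bromo-3-methoxyphenol | COc1cc(O)ccc1Br | starting material
25 | (4-bromo-3-methoxyphenoxy)triisopropylsilane | COc1cc(O[Si](C(C)C)(C(C)C)C(C)C)ccc1Br | intermediate
26 | [2-methoxy-4-(triisopropylsilyloxy)phenyl]lithium (not isolated) | COc1cc(O[Si](C(C)C)(C(C)C)C(C)C)ccc1[Li] | intermediate
27 | [2-methoxy-4-(triisopropylsilyloxy)phenyl]boronic acid | COc1cc(O[Si](C(C)C)(C(C)C)C(C)C)ccc1B(O)O | intermediate
28 | (2S)-8-[(2R)-lavandulyl]-2-[2-methoxy-4-(triisopropylsilyloxy)phenyl]-7-(triisopropylsilyloxy)chroman-4-one | C=C(C)[C@H](CC=C(C)C)Cc1c(O[Si](C(C)C)(C(C)C)C(C)C)ccc2c1O[C@H](c1ccc(O[Si](C(C)C)(C(C)C)C(C)C)cc1OC)CC2=O | intermediate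
29 | alopecurone G, (2S)-7-hydroxy-2-(4-hydroxy-2-methoxyphenyl)-8-[(2R)-lavandulyl]chroman-4-one | C=C(C)[C@H](CC=C(C)C)Cc1c(O)ccc2c1O[C@H](c1ccc(O)cc1OC)CC2=O | target

Total step count: 19.
Longest linear sequence: 14 steps (steps 1–4, 8–15, 18 and 19).

Steps most likely to fail

Step 8. Enantiopurity may erode through fluoride- or imidazole-mediated enolisation of the aryl ester. The quinone methide may oligomerise, or it may alkylate the free carbene and shut the catalysis down. The fallback replaces catalyst control by auxiliary control; it sets out from 10 and 5 and returns at 13. (4S)-4-Benzyloxazolidin-2-one, lithiated with n-BuLi in THF at -78 °C, is acylated by 10 to give N-acyl oxazolidinone F1. Evans asymmetric alkylation follows (NaHMDS, THF, -78 °C, then 5, which here reacts as a plain SN2 electrophile with its silyl ether intact). It should give alkylated imide F2, because the benzyl group of the auxiliary shields one face of the chelated Z-enolate and fixes R at the new centre. TBAF/AcOH in THF frees phenol imide F3. Its phenol attacks the exocyclic imide carbonyl (6-exo-trig, catalytic DMAP if needed), expels the auxiliary and gives 13.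

Step 18. Protodeboronation of the electron-rich, ortho-substituted boronic acid may outrun the slow insertion into the vinylogous ester. Base-induced retro-oxa-Michael opening may also erode C2. The fallback builds the heterocycle from a chalcone and sorts the C2 epimers by reagent control; it sets out from 21 and 25 and returns at 28.
- Aryllithium 26, made from 25 as in step 17, is quenched with DMF to give 2-methoxy-4-(triisopropylsilyloxy)benzaldehyde F4.
- Pyrrolidine-mediated aldol condensation of F4 with 21 (EtOH, 50 °C) gives 2'-hydroxychalcone F5.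
- NaOAc in hot EtOH closes F5 by oxa-Michael addition to flavanone epimer mixture F6.
- Asymmetric transfer hydrogenation is then run as a kinetic resolution (RuCl[(R,R)-TsDPEN](p-cymene), HCO2H/Et3N, stopped near half conversion). It should reduce the 2R epimer to cis-flavan-4-ol F7 and leave the 2S epimer, which is 28 and is separated by chromatography.

Step 13. Lateral (benzylic) or allylic metalation may compete with ring metalation, the base may attack silicon, or the aryllithium may merely enolise the acetamide. The fallback swaps carbanion chemistry for phenoxide-directed electrophilic substitution; it sets out from 17 and returns at 21. The MOM group is removed first (TMSOTf, 2,2'-bipyridyl, MeCN; then H2O), through aryl TMS ether F8, to give lavandulyl phenol F9. Casnati–Skattebøl ortho-formylation (MgCl2, Et3N, paraformaldehyde, MeCN, reflux) can reach only the one free position ortho to the phenol and gives salicylaldehyde F10. Excess MeMgBr (THF, 0 °C) gives benzylic carbinol F11, whose carbinol configuration is of no consequence. MnO2 in CH2Cl2 oxidises it to 21.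

Further compounds
F1 | step 8 | (4S)-4-benzyl-3-(5-methylhex-4-enoyl)oxazolidin-2-one | CC(C)=CCCC(=O)N1[C@@H](Cc2ccccc2)COC1=O
F2 | step 8 | (4S)-4-benzyl-3-{(2R)-2-[2-(tert-butyldimethylsilyloxy)-6-(methoxymethoxy)benzyl]-5-methylhex-4-enoyl}oxazolidin-2-one | CC(C)=CC[C@H](Cc1c(OCOC)cccc1O[Si](C)(C)C(C)(C)C)C(=O)N1[C@@H](Cc2ccccc2)COC1=O
F3 | step 8 | (4S)-4-benzyl-3-{(2R)-2-[2-hydroxy-6-(methoxymethoxy)benzyl]-5-methylhex-4-enoyl}oxazolidin-2-one | CC(C)=CC[C@H](Cc1c(OCOC)cccc1O)C(=O)N1[C@@H](Cc2ccccc2)COC1=O
F4 | step 18 | 2-methoxy-4-(triisopropylsilyloxy)benzaldehyde | COc1cc(O[Si](C(C)C)(C(C)C)C(C)C)ccc1C=O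
F5 | step 18 | (E)-1-{2-hydroxy-3-[(2R)-lavandulyl]-4-(triisopropylsilyloxy)phenyl}-3-[2-methoxy-4-(triisopropylsilyloxy)phenyl]prop-2-en-1-one | C=C(C)[C@H](CC=C(C)C)Cc1c(O[Si](C(C)C)(C(C)C)C(C)C)ccc(C(=O)/C=C/c2ccc(O[Si](C(C)C)(C(C)C)C(C)C)cc2OC)c1O
F6 | step 18 | 8-[(2R)-lavandulyl]-2-[2-methoxy-4-(triisopropylsilyloxy)phenyl]-7-(triisopropylsilyloxy)chroman-4-one, both C2 epimers | C=C(C)[C@H](CC=C(C)C)Cc1c(O[Si](C(C)C)(C(C)C)C(C)C)ccc2c1OC(c1ccc(O[Si](C(C)C)(C(C)C)C(C)C)cc1OC)CC2=O
F7 | step 18 | (2R,4R)-8-[(2R)-lavandulyl]-2-[2-methoxy-4-(triisopropylsilyloxy)phenyl]-7-(triisopropylsilyloxy)chroman-4-ol | C=C(C)[C@H](CC=C(C)C)Cc1c(O[Si](C(C)C)(C(C)C)C(C)C)ccc2c1O[C@@H](c1ccc(O[Si](C(C)C)(C(C)C)C(C)C)cc1OC)C[C@H]2O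
F8 | step 13 | {2-[(2R)-lavandulyl]-3-(trimethylsilyloxy)phenoxy}triisopropylsilane | C=C(C)[C@H](CC=C(C)C)Cc1c(O[Si](C)(C)C)cccc1O[Si](C(C)C)(C(C)C)C(C)C
F9 | step 13 | 2-[(2R)-lavandulyl]-3-(triisopropylsilyloxy)phenol | C=C(C)[C@H](CC=C(C)C)Cc1c(O)cccc1O[Si](C(C)C)(C(C)C)C(C)C
F10 | step 13 | 2-hydroxy-3-[(2R)-lavandulyl]-4-(triisopropylsilyloxy)benzaldehyde | C=C(C)[C@H](CC=C(C)C)Cc1c(O[Si](C(C)C)(C(C)C)C(C)C)ccc(C=O)c1O
F11 | step 13 | 6-(1-hydroxyethyl)-2-[(2R)-lavandulyl]-3-(triisopropylsilyloxy)phenol, both carbinol epimers | C=C(C)[C@H](CC=C(C)C)Cc1c(O[Si](C(C)C)(C(C)C)C(C)C)ccc(C(C)O)c1O
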